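**Assumptions.**
(i) Normal-series (+)-sclareolide (C10-Me β, H5 α, H9 α, C8-O α, C11 β) is the chiral source. Four suprafacial 1,2-shifts of this series (H9 α→C8, Me10 β→C9, H5 α→C10, Me4 β→C5) give C5-Me β, C8-Me β with H α, C9-Me β with the C11 side chain α, and H10 α. I checked this against the target SMILES, and it matches.
(ii) Proton loss from the final C4 cation favors the trisubstituted endocyclic Δ3 alkene over the exocyclic alkene. Any exocyclic isomer formed is carried on unseparated and is unchanged by step 2, because it is already that step's product.

## Retrosynthetic overview
1. The ArCH2–C9 bond is made last, by photochemical Ni/photoredox decarboxylative arylation of the redox-active ester of the C9 acetic acid. The sclareolide carbonyl carbon is lost as CO2.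
2. The exocyclic C4=CH2 comes from the endocyclic Δ3 alkene by photochemical contra-thermodynamic positional isomerization.
3. The rearranged decalin (C5 quaternary Me, C8 CH–Me, C9 quaternary Me, H10) comes from (+)-sclareolide by lactone ionization at C8, four Wagner–Meerwein shifts (H9, Me10, H5, Me4) and proton loss.
4. Both rings are already present in sclareolide, so no ring is formed. The cascade only relocates H and Me groups, and all stereocenters are inherited from the chiral pool.

## Route

**Step 1**
Reactants: 1 (+)-sclareolide
Product: 2 rearranged Δ3 acid (4,9-friedo-decalin acetic acid, endocyclic trisubstituted alkene)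
Conditions: BF3·OEt2 (4 equiv), CH2Cl2, –20 °C → 25 °C, 8 h; aqueous NaHCO3, then 1 M HCl workup
Reagents that add atoms: none
Why: Proposed new method: BF3 opens the tertiary C8–O bond of the lactone to give the C8 cation, and the carboxylate stays bound to boron. The cascade follows the biosynthetic friedo-rearrangement, with four antiperiplanar suprafacial shifts (H9α→C8, Me10β→C9, H5α→C10, Me4β→C5). These set C8-H α, Me-9 β (pushing the side chain to α), H-10 α and Me-5 β, so every stereocenter follows from the stereocenters of 1. The closest known reaction type is the BF3-mediated backbone rearrangement of drimenyl arenes, here run on a lactone that ends as a CH2CO2H side chain. The congested C10 γ-lactone is a reversible dead end, and E1 loss of a C3 proton from the C4 cation is the irreversible exit.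

**Step 2**
Reactants: 2 rearranged Δ3 acid
Product: 3 rearranged exocyclic 4(11)-ene acid
Conditions: TBADT (2 mol %), Co(dmgH)2pyCl (5 mol %), MeCN, 390 nm LEDs, 25 °C, 24 h
Reagents that add atoms: none
Why: Contra-thermodynamic positional alkene isomerization by decatungstate HAT/cobaloxime dual catalysis. HAT from an allylic C–H of 2 gives an allyl radical, and Co captures it at the primary terminus. SE2′ protodemetalation then places H at C3 and gives the less substituted exocyclic alkene, which reacts poorly in further HAT. No stereocenter is touched. This is known reactivity applied to a new substrate class, an endocyclic alkene next to a quaternary center in a terpenoid acid.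

**Step 3**
Reactants: 3 exocyclic acid; 4 N-hydroxyphthalimide
Product: 5 NHPI redox-active ester of 3
Conditions: NHPI (1.2 equiv), DIC (1.2 equiv), DMAP (0.1 equiv), CH2Cl2, 25 °C, 4 h
Reagents that add atoms: none (NHPI, O=C1c2ccccc2C(=O)N1O, is reactant 4)
Why: Steglich-type esterification makes the radical precursor. The alkene and all stereocenters are untouched.

**Step 4**
Reactants: 5 NHPI ester; 6 methyl 4-hydroxy-3-iodobenzoate
Product: 7 dictyoceratin C
Conditions: NiBr2·dtbbpy (10 mol %), 4CzIPN (2 mol %), Hantzsch ester (1.5 equiv), aryl iodide 6 (1.5 equiv), DMA, blue LEDs, 25 °C, 16 h
Reagents that add atoms: none (the aryl iodide is reactant 6)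
Why: Ni/photoredox reductive decarboxylative arylation. Single-electron reduction of the NHPI ester releases phthalimide and CO2 and gives the primary neopentyl radical on C11. Ni oxidative addition into the Ar–I bond, radical capture and reductive elimination then form the ArCH2–C9 bond. The C9 quaternary center is not involved, so it is not scrambled, and the exocyclic alkene and the methyl ester are inert.

## Compound list
1 | (+)-sclareolide | C[C@]12CCCC(C)(C)[C@@H]1CC[C@@]3(C)OC(=O)C[C@H]23 | starting material
2 | rearranged Δ3 acid (4,9-friedo-decalin acetic acid, 4-ene) | CC1=CCC[C@H]2[C@](C)(CC(=O)O)[C@@H](C)CC[C@]12C | intermediate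
3 | rearranged exocyclic 4(11)-ene acid | C=C1CCC[C@H]2[C@](C)(CC(=O)O)[C@@H](C)CC[C@]12C | intermediate
4 | N-hydroxyphthalimide | O=C1c2ccccc2C(=O)N1O | starting material
5 | NHPI ester of 3 | C=C1CCC[C@H]2[C@](C)(CC(=O)ON3C(=O)c4ccccc4C3=O)[C@@H](C)CC[C@]12C | intermediate
6 | methyl 4-hydroxy-3-iodobenzoate | COC(=O)c1ccc(O)c(I)c1 | starting material
7 | dictyoceratin C | C=C1CCC[C@H]2[C@](C)(Cc3cc(C(=O)OC)ccc3O)[C@@H](C)CC[C@]12C | target

## Totals
Total steps: 4. Longest linear sequence: 4 (1 → 2 → 3 → 5 → 7).

## Three steps most likely to fail
1. **Step 1 (the proposed new cascade).** The C10 γ-lactone or unrearranged Δ8/Δ7 acids could trap the material, or the cascade could stall partway.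
   Fallback (known chemistry, different approach): install the benzyl group before the rearrangement. Open sclareolide to the homodrimenoic acid, make its NHPI ester, and arylate it with methyl 4-acetoxy-3-iodobenzoate. Then run the precedented BF3·OEt2 backbone rearrangement of the aryl-drimene, where no nucleophilic carboxyl is present. Finally remove the acetate with K2CO3/MeOH, and isomerize any endocyclic alkene as in step 2.
2. **Step 2 (photochemical isomerization).** Competing HAT at the tertiary C8–H and C10–H bonds, or an incomplete Δ3 → exocyclic shift, would lower the yield.
   Fallback: make the methyl ester (TMSCHN2) and converge the alkenes by Mukaiyama hydration (Co(acac)2, PhSiH3, O2) to the C4 tertiary alcohol. Dehydrate with Martin sulfurane, separate the exocyclic alkene from the endocyclic isomer on AgNO3–silica (recycling the endocyclic isomer), and hydrolyze the ester (KOSiMe3) to give the exocyclic acid.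
3. **Step 4 (photochemical arylation).** The hindered neopentyl radical, the free ortho-iodophenol and the phenoxide binding Ni may all lower the yield.
   Fallback: use the same ester 5 in the non-photochemical Ni-catalyzed decarboxylative Negishi coupling with the arylzinc from methyl 4-(tert-butyldimethylsilyloxy)-3-iodobenzoate. Remove the silyl group with TBAF or HF·pyridine.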